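**Strategy.** The 1,2-dioxane ring (O1–O2–C3–C4–C5–C6) is cut across C4–C5 and O1–C6. This leaves butanal (C3, C4 and the C4 ethyl), dioxygen (O1–O2) and a chiral triene whose terminal C5=C6 alkene already carries the C6 ethyl group and the whole C7–C14 side chain. The key step, an aerobic enamine radical-cation [2+2+2] union, exploits that C4 is the α-carbon of an aldehyde-level C3 and that C6 is a tertiary allylic carbon: C4–C5 and C6–O1 form in one operation and the hydroperoxide closes onto C3 as a 1,2-dioxan-3-ol. Peroxycarbenium alkylation at C3 then adds the acetic acid arm cis to the C4 ethyl group.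

Key step: step 6

Remark: atoms are numbered C1 (carboxyl carbon), C2, ring C3–C6 with O2 on C3 and O1 on C6, side chain C7–C14. The sense of induction of the amino-alcohol ligand (step 1) and of the imidazolidinone (step 6) is assumed to follow their accepted transition-state models; the mirror-image catalyst would be used if either proved opposite.

Step 1
Reactants: 1 (E)-pent-2-enal
Product: 2 (R,E)-hept-4-en-3-ol
Conditions: Et2Zn (1.5 equiv), (2R)-(+)-3-exo-morpholinoisoborneol (5 mol %), hexane/toluene, 0 °C; then 1 M HCl
Reagents that add atoms: diethylzinc, CC[Zn]CC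
Why: Amino-alcohol-catalysed enantioselective 1,2-addition of a dialkylzinc to an aldehyde; the (2R) ligand is the mirror image of the one that gives (S)-carbinols, so ethyl should be delivered to the face that gives the (R)-carbinol.

Step 2
Reactants: 2 (R,E)-hept-4-en-3-ol
Product: 3 ethyl (R,E)-3-ethylhept-4-enoate
Conditions: MeC(OEt)3 (6 equiv), EtCO2H (cat.), 140 °C, distil off EtOH
Reagents that add atoms: triethyl orthoacetate, CC(OCC)(OCC)OCC
Why: Johnson–Claisen [3,3] rearrangement through a chair with the carbinol ethyl group equatorial, which transfers the (R)-carbinol configuration suprafacially to the new C10 stereocentre (R) and gives the (E)-C11=C12 alkene.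

Step 3
Reactants: 3 ethyl (R,E)-3-ethylhept-4-enoate
Product: 4 (R,E)-3-ethylhept-4-enal
Conditions: DIBAL-H (1.1 equiv), CH2Cl2, −78 °C; aqueous work-up
Reagents that add atoms: none
Why: Partial reduction of an ester to the aldehyde via the tetrahedral aluminium hemiacetal that is stable at −78 °C; the β-stereocentre is not epimerisable.

Step 4
Reactants: 4 (R,E)-3-ethylhept-4-enal
Product: 5 (R,E)-4-ethyloct-5-en-1-yne
Conditions: dimethyl (1-diazo-2-oxopropyl)phosphonate, K2CO3, MeOH, 0 °C to rt
Reagents that add atoms: dimethyl (1-diazo-2-oxopropyl)phosphonate, COP(=O)(OC)C(=[N+]=[N-])C(C)=O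
Why: Seyferth–Gilbert homologation in its Ohira–Bestmann form converts the aldehyde to the terminal alkyne (C7≡C8) under mild base that does not touch the remote stereocentre or alkene.

Step 5
Reactants: 5 (R,E)-4-ethyloct-5-en-1-yne; 6 2-bromobut-1-ene
Product: 9 (3E,6R,7E)-2,4,6-triethyldeca-1,3,7-triene, via vinylcopper 7 (not isolated), via vinylzinc bromide 8 (not isolated)
Conditions: EtMgBr, CuBr·SMe2, Et2O/Me2S, −45 to −25 °C, then 5; then ZnBr2, THF, Pd(PPh3)4 (5 mol %), 6, −20 °C to rt
Reagents that add atoms: ethylmagnesium bromide, CC[Mg]Br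
Why: syn-Carbocupration of the terminal alkyne puts ethyl on the internal carbon C8 and copper cis to it on C7; copper-to-zinc transmetalation and zerovalent-palladium-catalysed Negishi-type coupling with 6 proceed with retention, fixing the (E)-C7=C8 geometry.

Step 6
Reactants: 9 (3E,6R,7E)-2,4,6-triethyldeca-1,3,7-triene; 10 butanal
Product: 12 (4S,6R)-4,6-diethyl-6-[(1E,4R,5E)-2,4-diethylocta-1,5-dien-1-yl]-1,2-dioxan-3-ol, via hydroperoxy aldehyde 11 (not isolated)
Conditions: 10 (3 equiv, slow addition), (2R,5R)-5-benzyl-2-tert-butyl-3-methylimidazolidin-4-one·TFA (20 mol %), [Fe(phen)3](PF6)3 (10 mol %), O2 (1 atm), H2O (2 equiv), DME, −20 °C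
Reagents that add atoms: dioxygen, O=O
Why: Proposed new method: the imidazolidinone and 10 form an (E)-enamine that [Fe(phen)3](PF6)3 oxidises to a 3π-electron radical cation, which adds to the unsubstituted diene terminus C5 of 9; the tetraalkyl allyl radical captures O2 at C6, the divalent iron complex reduces the peroxyl radical and returns to the trivalent state (redox-neutral overall), and hydrolysis of the iminium releases 11, which closes to 12. The closest known reaction types are SOMO-activated α-alkylation of aldehydes with olefins and the manganese triacetate/O2 synthesis of 1,2-dioxan-3-ols from 1,3-dicarbonyl compounds and alkenes; the enamine radical cation here takes the place of the dicarbonyl radical. The 1,2-dioxane ring closes by 6-exo-trig addition of the C6 hydroperoxide oxygen to the C3 carbonyl (iminium) carbon, a reversible hemiacetalisation that leaves C3 as an anomeric mixture of no consequence. C4 (S) is set by the catalyst: its benzyl group shields the Si face of the enamine α-carbon, so C5 bonds to the Re face. C6 is created in the O2 capture far from the catalyst, so only weak 1,3-induction from C4 is expected and the (6R) epimer (ethyl groups cis) is to be separated from its C6 epimer by chromatography. The step needs attack at C5 (the only unsubstituted, least hindered alkene terminus, giving the most stabilised radical) and oxygenation at C6 and not C8 (favoured because O2 addition to the congested allyl radical is reversible and only the C6 hydroperoxide can close the six-membered hemiacetal on C3).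

Step 7
Reactants: 12 (4S,6R)-4,6-diethyl-6-[(1E,4R,5E)-2,4-diethylocta-1,5-dien-1-yl]-1,2-dioxan-3-ol
Product: 13 (4S,6R)-4,6-diethyl-6-[(1E,4R,5E)-2,4-diethylocta-1,5-dien-1-yl]-3-methoxy-1,2-dioxane
Conditions: MeOH, PPTS (cat.), 3 Å MS, 0 °C to rt
Reagents that add atoms: methanol, CO
Why: Acid-catalysed acetalisation of the peroxy hemiacetal; PPTS is mild enough to leave the tertiary allylic C6–O1 bond intact, and the C3 anomers converge in the next step.

Step 8
Reactants: 13 (4S,6R)-4,6-diethyl-6-[(1E,4R,5E)-2,4-diethylocta-1,5-dien-1-yl]-3-methoxy-1,2-dioxane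
Product: 14 methyl 2-[(3S,4S,6R)-4,6-diethyl-6-[(1E,4R,5E)-2,4-diethylocta-1,5-dien-1-yl]-1,2-dioxan-3-yl]acetate
Conditions: CH2=C(OMe)OTBS (3 equiv), TMSOTf (0.3 equiv), CH2Cl2, −78 °C
Reagents that add atoms: tert-butyl[(1-methoxyethenyl)oxy]dimethylsilane, C=C(OC)O[Si](C)(C)C(C)(C)C
Why: Lewis-acid ionisation of the peroxy acetal gives a cyclic peroxycarbenium ion that is trapped by the silyl ketene acetal (Mukaiyama-type addition); in the half-chair with the C4 and C6 ethyl groups pseudo-equatorial (the alternative has them syn-diaxial) axial attack through a chair-like transition state places the new C3 substituent cis to the C4 ethyl group, which is (3S).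

Step 9
Reactants: 14 methyl 2-[(3S,4S,6R)-4,6-diethyl-6-[(1E,4R,5E)-2,4-diethylocta-1,5-dien-1-yl]-1,2-dioxan-3-yl]acetate
Product: 15 Plakortide N, 2-[(3S,4S,6R)-4,6-diethyl-6-[(1E,4R,5E)-2,4-diethylocta-1,5-dien-1-yl]-1,2-dioxan-3-yl]acetic acid
Conditions: LiOH·H2O, THF/H2O, 0 °C; then 1 M HCl to pH 3 at 0 °C
Reagents that add atoms: lithium hydroxide, [Li+].[OH-]
Why: Saponification of the methyl ester; dialkyl peroxides tolerate cold LiOH, and the carboxylate formed disfavours E1cB opening of the β-peroxy ester, so no stereocentre is touched.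

**Compound list**

1 | (E)-pent-2-enal | CC/C=C/C=O | starting material
2 | (R,E)-hept-4-en-3-ol | CC/C=C/[C@H](O)CC | intermediate
3 | ethyl (R,E)-3-ethylhept-4-enoate | CC/C=C/[C@H](CC)CC(=O)OCC | intermediate
4 | (R,E)-3-ethylhept-4-enal | CC/C=C/[C@H](CC)CC=O | intermediate
5 | (R,E)-4-ethyloct-5-en-1-yne | CC/C=C/[C@H](CC)CC#C | intermediate
6 | 2-bromobut-1-ene | C=C(Br)CC | starting material
7 | [(1E,4R,5E)-2,4-diethylocta-1,5-dien-1-yl]copper (vinylcopper, MgBr2/SMe2 complex) | CC/C=C/[C@H](CC)C/C(=C/[Cu])CC | intermediate
8 | [(1E,4R,5E)-2,4-diethylocta-1,5-dien-1-yl]zinc bromide | CC/C=C/[C@H](CC)C/C(=C/[Zn]Br)CC | intermediate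
9 | (3E,6R,7E)-2,4,6-triethyldeca-1,3,7-triene | CC/C=C/[C@H](CC)C/C(=C/C(CC)=C)CC | intermediate
10 | butanal | CCCC=O | starting material
11 | (2S,4R,5E,8R,9E)-2,4,6,8-tetraethyl-4-hydroperoxydodeca-5,9-dienal | CC/C=C/[C@H](CC)C/C(=C/[C@](CC)(OO)C[C@H](CC)C=O)CC | intermediate
12 | (4S,6R)-4,6-diethyl-6-[(1E,4R,5E)-2,4-diethylocta-1,5-dien-1-yl]-1,2-dioxan-3-ol (C3 anomers) | CC/C=C/[C@H](CC)C/C(=C/[C@@]1(CC)C[C@H](CC)C(O)OO1)CC | intermediate
13 | (4S,6R)-4,6-diethyl-6-[(1E,4R,5E)-2,4-diethylocta-1,5-dien-1-yl]-3-methoxy-1,2-dioxane (C3 anomers) | CC/C=C/[C@H](CC)C/C(=C/[C@@]1(CC)C[C@H](CC)C(OC)OO1)CC | intermediate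
14 | methyl 2-[(3S,4S,6R)-4,6-diethyl-6-[(1E,4R,5E)-2,4-diethylocta-1,5-dien-1-yl]-1,2-dioxan-3-yl]acetate | CC/C=C/[C@H](CC)C/C(=C/[C@@]1(CC)C[C@H](CC)[C@H](CC(=O)OC)OO1)CC | intermediate
15 | Plakortide N, 2-[(3S,4S,6R)-4,6-diethyl-6-[(1E,4R,5E)-2,4-diethylocta-1,5-dien-1-yl]-1,2-dioxan-3-yl]acetic acid | CC/C=C/[C@H](CC)C/C(=C/[C@@]1(CC)C[C@H](CC)[C@H](CC(=O)O)OO1)CC | target

**Totals.** Total step count: 9. Longest linear sequence: 9 steps (1 to 15); 6 and 10 enter as commercial partners in steps 5 and 6.

**Steps most likely to fail**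

Step 6 (key step). What may go wrong: capture of O2 by the enamine radical cation before it adds to the diene (α-oxygenation of butanal), acyl-radical autoxidation of the excess aldehyde, irreversible oxygenation of the allyl radical at C8, and lack of facial control when the C6–O1 bond forms. Fallback with known reactions only, setting out from 10 and 5 and coming back at 13: butanal 10 is alkylated with 1-bromobutan-2-one under photoredox/imidazolidinone catalysis (Ru(bpy)3Cl2, the trans-2-tert-butyl-3,5-dimethylimidazolidin-4-one enantiomer that exposes the Re face of the enamine, 2,6-lutidine, visible light). This gives (S)-2-ethyl-4-oxohexanal F1, whose aldehyde is masked with HC(OMe)3/MeOH/PPTS as (S)-5-(dimethoxymethyl)heptan-3-one F2. Alkyne 5 is carbocuprated as in step 5 and vinylcopper 7 is quenched with I2 to give (1E,4R,5E)-2,4-diethyl-1-iodoocta-1,5-diene F3. Iodine–lithium exchange (t-BuLi, Et2O, −78 °C) gives [(1E,4R,5E)-2,4-diethylocta-1,5-dien-1-yl]lithium F4, which adds to the ketone of F2 to give the tertiary allylic alcohol (2S,5E,8R,9E)-2,4,6,8-tetraethyl-1,1-dimethoxydodeca-5,9-dien-4-ol F5 as both carbinol epimers. Ethereal H2O2 with catalytic TsOH then converts the acetal to the hydroperoxy acetal and closes the ring by intramolecular SN1 substitution at the tertiary allylic carbon, for which only the six-membered mode at C6 is available; this gives 13 after separation of the C6 epimers.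

Step 8. What may go wrong: Lewis-acid ionisation of the tertiary allylic C6–O1 bond in competition with loss of methoxide, and attack on the peroxycarbenium ion from the face that gives the 3,4-trans isomer. Fallback setting out from 12 and coming back at 14: lactol 12 reacts through its open form with trimethyl phosphonoacetate (LiCl, i-Pr2NEt, MeCN) in a Horner–Wadsworth–Emmons olefination to give methyl (2E,4S,6R,7E,10R,11E)-4,6,8,10-tetraethyl-6-hydroperoxytetradeca-2,7,11-trienoate F6. Et2NH in CF3CH2OH then closes the ring by intramolecular 6-exo-trig peroxy-Michael addition to give 14 together with its C3 epimer, which is removed by chromatography.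

Step 5. What may go wrong: incomplete copper-to-zinc transmetalation, homocoupling or protodemetalation of vinylcopper 7 in the one-pot coupling with the hindered bromide 6. Fallback setting out from 5 and 6 and coming back at 9: vinylcopper 7 is quenched with I2 and the vinyl iodide F3 (the compound also used in the fallback for step 6) is isolated. Bromide 6 is converted with Mg in THF to but-1-en-2-ylmagnesium bromide F7, and Pd(PPh3)4-catalysed Kumada coupling of F3 with F7 gives 9 with retention of the alkene geometry.

**Further compounds**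

F1 | step 6 | (S)-2-ethyl-4-oxohexanal | CCC(=O)C[C@H](CC)C=O
F2 | step 6 | (S)-5-(dimethoxymethyl)heptan-3-one | CCC(=O)C[C@H](CC)C(OC)OC
F3 | step 6 | (1E,4R,5E)-2,4-diethyl-1-iodoocta-1,5-diene | CC/C=C/[C@H](CC)C/C(=C/I)CC
F4 | step 6 | [(1E,4R,5E)-2,4-diethylocta-1,5-dien-1-yl]lithium | CC/C=C/[C@H](CC)C/C(=C/[Li])CC
F5 | step 6 | (2S,5E,8R,9E)-2,4,6,8-tetraethyl-1,1-dimethoxydodeca-5,9-dien-4-ol (both carbinol epimers) | CC/C=C/[C@H](CC)C/C(=C/C(O)(CC)C[C@H](CC)C(OC)OC)CC
F6 | step 8 | methyl (2E,4S,6R,7E,10R,11E)-4,6,8,10-tetraethyl-6-hydroperoxytetradeca-2,7,11-trienoate | CC/C=C/[C@H](CC)C/C(=C/[C@](CC)(OO)C[C@H](CC)/C=C/C(=O)OC)CC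
F7 | step 5 | but-1-en-2-ylmagnesium bromide | C=C(CC)[Mg]Br
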